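## The problem

Kazinol E is a flavan: ring A is fused to the dihydropyran ring C, and ring B sits on C2, the only stereocentre, which is S. No other stereocentre can relay control to C2, so it has to be set by a reagent and then kept intact to the end. Three C5 units decorate the skeleton: a 1,1-dimethylallyl group at C6 next to the C7 hydroxyl, and two prenyl groups on the adjacent carbons C2' and C3', which make ring B pentasubstituted and crowd the C1'–C2 bond. The molecule tolerates little. The free catechol (O4', O5') oxidises easily, ortho-prenyl and ortho-(1,1-dimethylallyl) phenols cyclise under acid, and the latter drifts by the abnormal Claisen pathway when heated as the free phenol. The three alkenes exclude late hydrogenation and hydroboration, and a free 4'-hydroxyl para to C1' can open the C2–O1 bond through a para-quinone methide under hot base, which would racemise C2. The enabling feature is positional: C6 is ortho to O7, C3' is ortho to O4' and C2' is para to O5'. Each C5 unit can therefore start on oxygen and be carried to carbon by [3,3] shifts, provided the competing ortho carbons C8 and C6' are occupied.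

## Retrosynthesis

**Unmasking (23 from 22 from 21).** Three O–acyl bonds and two C–Br bonds are cut last. The butanoates are present because the phenols are trapped as they form in the key step, and the bromines are the blocking groups of that step. Taking bromine off first (21 to 22) keeps the phenols masked during the radical reduction and leaves the free catechol and the 4'-hydroxyflavan of 23 to the final operation. An ionic debromination by halogen–metal exchange would instead need an exchange of protecting groups. The forward steps must remove bromine without touching three alkenes and cleave the esters without harming the catechol or C2.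

**The three C5 units (21 from 18).** The bonds C6–C(quaternary), C3'–CH2 and C2'–CH2 are cut and each C5 unit is returned to the neighbouring oxygen as an allyl-type ether. Friedel–Crafts prenylation would give neither the 1,1-dimethylallyl group nor site control, and cross-coupling would demand a hexasubstituted ring B halide and hindered couplings. Precursor 18 carries no C-bound C5 unit at all; all three arrive by O-alkylation. The forward reaction must send each group to the right carbon (the task of the bromines at C8 and C6'), keep the new phenols from reacting further, and leave C2 untouched.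

**The tertiary ether (18 from 17 from 15 and 16).** The O4'–C bond is cut. A 1,1-dimethylallyl aryl ether cannot be made by direct SN2 alkylation, so the propargylic chloride 16 is used and the alkyne of 17 is semi-hydrogenated. This ether is the most labile of the three towards heat and acid and is therefore made last. Phenol 15 is simpler by one C5 unit.

**Ring C and the O4' mask (15 from 14 from 13).** The O1–C2 bond is cut, which moves the stereochemical problem to an open-chain carbinol, 13. The other ring bond, O1–C8a, would need an aryl C–O coupling in the presence of two aryl bromides. The MOM group of 14 keeps O4' distinct from the two prenylated oxygens and prevents a free para-hydroxyl during ring closure. The closure must invert C2 cleanly.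

**The stereocentre and the three-carbon bridge (13 from 12 from 11 from 10 and 4).** The C3–C4 bond is cut by an aldol condensation that places the carbonyl on the ring B side. The usual chalcone, with the carbonyl on ring A, leads to flavanones, whose C2 is formed by a reversible conjugate addition and is harder to control. Ketone 10 and aldehyde 4 are plain aromatic building blocks. The forward steps must saturate the enone without touching prenyl alkenes or aryl bromides, and reduce the aryl ketone under reagent control.

**The ring B ketone (10 from 9 from 8 from 7 from 6 from 5).** Commercial 5 already has bromine at the carbon that becomes C6' and has its two oxygens differentiated. The methyl ether cannot be removed once prenyl ethers are present, so it is exchanged at the outset: demethylation to catechol 6, MOM on the more acidic 4-hydroxyl (7), and prenyl on the 3-hydroxyl (8). Methyl addition and oxidation then turn the formyl group into the acetyl group of 10.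

**The ring A aldehyde (4 from 2 from 1).** Formylation of 1 gives 2, with bromine at the future C8. The 4-hydroxyl is prenylated with 3, and the 2-hydroxyl stays free as the nucleophile of the ring closure.

## Roads not taken

**Alternative 1:** The cut is the C2–C3 bond, reached through a ring-contracted relay. The key step would give methyl (2S,3R)-cis-2-[4,5-bis(methoxymethoxy)-2,3-bis(3-methylbut-2-enyl)phenyl]-6-(3-methylbut-2-enyloxy)-2,3-dihydrobenzofuran-3-carboxylate A1. Dirhodium tetrakis[N-phthaloyl-(R)-tert-leucinate], Rh2(R-PTTL)4, would decompose the diazo ester methyl 2-diazo-2-[2-{[4,5-bis(methoxymethoxy)-2,3-bis(3-methylbut-2-enyl)phenyl]methoxy}-4-(3-methylbut-2-enyloxy)phenyl]acetate A2, and the carbenoid would insert into the benzylic ether C–H bond.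

- Merits: C2 is set by a catalyst in a C–C bond-forming step, no substitution at a benzylic carbinol is needed, and A2 is assembled by a simple etherification.
- Weak points: the carbenoid meets three trisubstituted alkenes and an allylic ether oxygen, so cyclopropanation and oxonium ylide formation compete with insertion into a C–H bond flanked by an ortho prenyl group. The five-membered ring of A1 must then be expanded by ester reduction, activation and a cationic 1,2-aryl shift next to acid-sensitive prenyl groups, and the C3 stereocentre made in the key step is discarded. Ring B must already carry both prenyl groups, so the hardest substitution pattern is moved into a building block. The C6 unit is still missing and would face the C6/C8 choice without a blocking group.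
- Comparison: this road is better in how C2 is set. The chosen plan offers in return that all three C5 units come from O-alkylation and one thermolysis, with no carbenoid near an alkene and no skeletal rearrangement.

**Alternative 2:** The cuts are C4a–C4 and O1–C8a, made in one Catellani annulation. The product would be (2S)-2-[4,5-bis(methoxymethoxy)-2,3-bis(3-methylbut-2-enyl)phenyl]-7-(3-methylbut-2-enyloxy)chroman A3. It would come from 1-iodo-3-(3-methylbut-2-enyloxy)benzene A4 and (1S)-3-bromo-1-[4,5-bis(methoxymethoxy)-2,3-bis(3-methylbut-2-enyl)phenyl]propan-1-ol A5 with Pd(OAc)2, a triarylphosphine, norbornene and Cs2CO3.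

- Merits: it is the most convergent of the four plans, and the stereocentre of A5 is not touched by the bond formation.
- Weak points: A4 has two free ortho positions, whereas this annulation normally relies on one being blocked, so double or misplaced alkylation is to be expected. Reductive elimination of a secondary benzylic alkoxide competes with β-hydride elimination to the ketone. Zerovalent palladium can also ionise the aryl prenyl ether. A5 again hides the vicinal diprenyl catechol in a building block, and A3 still lacks the C6 unit.
- Comparison: this road is shorter in its longest linear sequence and needs no blocking groups. The chosen plan offers in return a solution for ring B itself and for the C6/C8 choice.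

**Alternative 3:** The cuts are the two prenyl C=C bonds, with the vicinal diprenyl unit carried as a fused cyclohexene. The product would be (2S)-2-[4,5-bis(methoxymethoxy)-2,3-bis(3-methylbut-2-enyl)phenyl]-7-(tert-butyldimethylsilyloxy)chroman A6. OsO4 with NaIO4 would cleave the alkene of (2S)-2-[3,4-bis(methoxymethoxy)-5,8-dihydronaphthalen-1-yl]-7-(tert-butyldimethylsilyloxy)chroman A7 to the dialdehyde 2,2'-{3-[(2S)-7-(tert-butyldimethylsilyloxy)chroman-2-yl]-5,6-bis(methoxymethoxy)-1,2-phenylene}diacetaldehyde A8, and two equivalents of Ph3P=C(CH3)2 would form both prenyl groups.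

- Merits: the carbocycle fixes the 2',3' pattern with no question of site selectivity, which is better than a para shift steered by a blocking group. The flavan can also be built without alkenes, so borane and hydrogenation are usable.
- Weak points: A8 has two enolisable arylacetaldehydes on adjacent carbons and would meet a strongly basic, non-stabilised ylide, so enolisation and intramolecular aldol condensation compete with olefination. After A6 the route still needs desilylation, O-prenylation, an unblocked Claisen shift that favours C8 over C6 in 7-allyloxychromans, and removal of MOM groups beside ortho-prenyl phenols.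
- Comparison: this road is superior for the regiochemistry of ring B. The chosen plan offers in return a much shorter endgame and control of the C6 unit.

Key step: step 15

## The route

Assumption: the tertiary 2-methylbut-3-en-2-yl ether of 18 rearranges at a clearly lower temperature than the two prenyl ethers, as is general for aryl 1,1-dimethylallyl ethers; the order of events in step 15 is written on that basis.

Step 1
Reactants: 1 2-bromoresorcinol
Product: 2 3-bromo-2,4-dihydroxybenzaldehyde
Conditions: POCl3, DMF, CH3CN, 0 °C → rt; then H2O, 50 °C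
Reagents that add atoms: N,N-dimethylformamide, CN(C)C=O; water, O
Why: Vilsmeier–Haack formylation of a resorcinol goes para to one hydroxyl and ortho to the other; the two such positions of 1 are equivalent and the carbon between the oxygens carries bromine, so one aldehyde should form.

Step 2
Reactants: 2 3-bromo-2,4-dihydroxybenzaldehyde; 3 1-bromo-3-methylbut-2-ene (prenyl bromide)
Product: 4 3-bromo-2-hydroxy-4-(3-methylbut-2-enyloxy)benzaldehyde
Conditions: 3 (1.05 equiv), KHCO3, DMF, 40 °C
Reagents that add atoms: none
Why: Williamson etherification; the 4-hydroxyl, para to the formyl group, is the more acidic and is not held in the hydrogen bond that ties the 2-hydroxyl to the carbonyl, so a weak base should alkylate it alone.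

Step 3
Reactants: 5 2-bromo-3-hydroxy-4-methoxybenzaldehyde (2-bromoisovanillin)
Product: 6 2-bromo-3,4-dihydroxybenzaldehyde
Conditions: BBr3, CH2Cl2, −78 °C → rt; then H2O
Reagents that add atoms: none
Why: Lewis-acid cleavage of an aryl methyl ether; the aldehyde and the aryl bromide are inert under these conditions, and the methyl group is removed here because it could not be removed once prenyl ethers are present.

Step 4
Reactants: 6 2-bromo-3,4-dihydroxybenzaldehyde
Product: 7 2-bromo-3-hydroxy-4-(methoxymethoxy)benzaldehyde
Conditions: MOMCl (1.05 equiv), K2CO3 (1.0 equiv), acetone, 0 °C → rt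
Reagents that add atoms: chloromethyl methyl ether, COCCl
Why: With one equivalent of base the more acidic 4-hydroxyl (para to the formyl group) is deprotonated and alkylated first, the usual selectivity of catechol aldehydes; MOM withstands the Grignard, base, hydrogenation and Mitsunobu steps that follow.

Step 5
Reactants: 7 2-bromo-3-hydroxy-4-(methoxymethoxy)benzaldehyde; 3 1-bromo-3-methylbut-2-ene
Product: 8 2-bromo-4-(methoxymethoxy)-3-(3-methylbut-2-enyloxy)benzaldehyde
Conditions: 3, K2CO3, DMF, rt
Reagents that add atoms: none
Why: Williamson etherification of the remaining phenol, which places the prenyl group on the oxygen that becomes O5'.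

Step 6
Reactants: 8 2-bromo-4-(methoxymethoxy)-3-(3-methylbut-2-enyloxy)benzaldehyde
Product: 9 racemic 1-[2-bromo-4-(methoxymethoxy)-3-(3-methylbut-2-enyloxy)phenyl]ethanol
Conditions: MeMgBr, THF, 0 °C; then aq. NH4Cl
Reagents that add atoms: methylmagnesium bromide, C[Mg]Br
Why: Grignard addition to an aldehyde; MeMgBr does not exchange with the aryl bromide at 0 °C, and the racemic stereocentre is removed in the next step.

Step 7
Reactants: 9 racemic 1-[2-bromo-4-(methoxymethoxy)-3-(3-methylbut-2-enyloxy)phenyl]ethanol
Product: 10 1-[2-bromo-4-(methoxymethoxy)-3-(3-methylbut-2-enyloxy)phenyl]ethanone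
Conditions: Dess–Martin periodinane, NaHCO3, CH2Cl2, 0 °C → rt
Reagents that add atoms: none
Why: Dess–Martin oxidation of a hindered benzylic alcohol; the buffer protects the MOM ether and the prenyl alkene is not affected.

Step 8
Reactants: 10 1-[2-bromo-4-(methoxymethoxy)-3-(3-methylbut-2-enyloxy)phenyl]ethanone; 4 3-bromo-2-hydroxy-4-(3-methylbut-2-enyloxy)benzaldehyde
Product: 11 (E)-1-[2-bromo-4-(methoxymethoxy)-3-(3-methylbut-2-enyloxy)phenyl]-3-[3-bromo-2-hydroxy-4-(3-methylbut-2-enyloxy)phenyl]prop-2-en-1-one
Conditions: KOH (aq., excess), EtOH, rt; neutralised with AcOH at 0 °C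
Reagents that add atoms: none
Why: Claisen–Schmidt condensation; the methyl ketone enolate adds to the aldehyde and dehydration gives the E-enone, and although the phenoxide of 4 slows the addition, salicylaldehydes are known to condense under these conditions. Neutralisation is kept cold and mild so that the 2-hydroxychalcone does not close to a flavylium salt.

Step 9
Reactants: 11 (E)-1-[2-bromo-4-(methoxymethoxy)-3-(3-methylbut-2-enyloxy)phenyl]-3-[3-bromo-2-hydroxy-4-(3-methylbut-2-enyloxy)phenyl]prop-2-en-1-one
Product: 12 1-[2-bromo-4-(methoxymethoxy)-3-(3-methylbut-2-enyloxy)phenyl]-3-[3-bromo-2-hydroxy-4-(3-methylbut-2-enyloxy)phenyl]propan-1-one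
Conditions: H2 (1 atm), RhCl(PPh3)3 (5 mol %), benzene/EtOH 1:1, rt
Reagents that add atoms: none
Why: Homogeneous hydrogenation with RhCl(PPh3)3 reduces the disubstituted conjugated alkene, while the trisubstituted prenyl alkenes and the aryl bromides should stay untouched.

Step 10
Reactants: 12 1-[2-bromo-4-(methoxymethoxy)-3-(3-methylbut-2-enyloxy)phenyl]-3-[3-bromo-2-hydroxy-4-(3-methylbut-2-enyloxy)phenyl]propan-1-one
Product: 13 (1R)-1-[2-bromo-4-(methoxymethoxy)-3-(3-methylbut-2-enyloxy)phenyl]-3-[3-bromo-2-hydroxy-4-(3-methylbut-2-enyloxy)phenyl]propan-1-ol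
Conditions: RuCl[(R,R)-TsDPEN](p-cymene) (2 mol %), HCO2H/Et3N (5:2), DMF, 30 °C
Reagents that add atoms: none
Why: Noyori–Ikariya asymmetric transfer hydrogenation of an aryl alkyl ketone; the (R,R) ligand delivers hydride to the face that gives the (R)-carbinol, in the same sense as acetophenone gives (R)-1-phenylethanol. Formic acid leaves the prenyl alkenes, the aryl bromides and the free phenol alone, whereas borane would hydroborate the alkenes.

Step 11
Reactants: 13 (1R)-1-[2-bromo-4-(methoxymethoxy)-3-(3-methylbut-2-enyloxy)phenyl]-3-[3-bromo-2-hydroxy-4-(3-methylbut-2-enyloxy)phenyl]propan-1-ol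
Product: 14 (2S)-8-bromo-2-[2-bromo-4-(methoxymethoxy)-3-(3-methylbut-2-enyloxy)phenyl]-7-(3-methylbut-2-enyloxy)chroman
Conditions: PPh3, DIAD, THF, 0 °C → rt
Reagents that add atoms: none
Why: Intramolecular Mitsunobu etherification (6-exo-tet); the acidic bromophenol displaces the alkoxyphosphonium group with inversion, so the (R)-alcohol gives the (S)-chroman. The electron-withdrawing bromine next to the carbinol carbon should temper the ionisation that the para-alkoxy group would otherwise invite.

Step 12
Reactants: 14 (2S)-8-bromo-2-[2-bromo-4-(methoxymethoxy)-3-(3-methylbut-2-enyloxy)phenyl]-7-(3-methylbut-2-enyloxy)chroman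
Product: 15 3-bromo-4-[(2S)-8-bromo-7-(3-methylbut-2-enyloxy)chroman-2-yl]-2-(3-methylbut-2-enyloxy)phenol
Conditions: TMSOTf, 2,2'-bipyridyl, CH3CN, 0 °C → rt; then H2O
Reagents that add atoms: none
Why: The silyl triflate buffered by 2,2'-bipyridyl activates only the acetal oxygen of the aryl MOM ether, and the aryl silyl ether formed is hydrolysed on aqueous work-up at neutral pH. The acid-labile aryl prenyl ethers and the benzylic C2–O1 bond should therefore be spared.

Step 13
Reactants: 15 3-bromo-4-[(2S)-8-bromo-7-(3-methylbut-2-enyloxy)chroman-2-yl]-2-(3-methylbut-2-enyloxy)phenol; 16 3-chloro-3-methylbut-1-yne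
Product: 17 (2S)-8-bromo-2-[2-bromo-4-(2-methylbut-3-yn-2-yloxy)-3-(3-methylbut-2-enyloxy)phenyl]-7-(3-methylbut-2-enyloxy)chroman
Conditions: 16 (1.5 equiv), DBU, CuCl2·2H2O (cat.), CH3CN, 0 °C
Reagents that add atoms: none
Why: Copper-catalysed O-alkylation of a phenol by a tertiary propargylic chloride gives the aryl 1,1-dimethylpropargyl ether at 0 °C; the low temperature keeps the 4'-phenoxide from opening ring C through a para-quinone methide.

Step 14
Reactants: 17 (2S)-8-bromo-2-[2-bromo-4-(2-methylbut-3-yn-2-yloxy)-3-(3-methylbut-2-enyloxy)phenyl]-7-(3-methylbut-2-enyloxy)chroman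
Product: 18 (2S)-8-bromo-2-[2-bromo-4-(2-methylbut-3-en-2-yloxy)-3-(3-methylbut-2-enyloxy)phenyl]-7-(3-methylbut-2-enyloxy)chroman
Conditions: H2 (1 atm), Pd/CaCO3 poisoned with Pb(OAc)2 (Lindlar catalyst), quinoline, EtOAc, rt; stopped after one equivalent of H2
Reagents that add atoms: none
Why: Lindlar semihydrogenation stops at the terminal alkene; trisubstituted alkenes and aryl bromides are inert to the poisoned catalyst. The product is handled cold and without acid, since it is the substrate of the thermal step.

Step 15
Reactants: 18 (2S)-8-bromo-2-[2-bromo-4-(2-methylbut-3-en-2-yloxy)-3-(3-methylbut-2-enyloxy)phenyl]-7-(3-methylbut-2-enyloxy)chroman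
Product: 21 (2S)-8-bromo-2-[2-bromo-3,4-bis(butanoyloxy)-5,6-bis(3-methylbut-2-enyl)phenyl]-6-(2-methylbut-3-en-2-yl)chroman-7-yl butanoate, via the 4'-butanoate of the first Claisen shift 19 (not isolated), via the 7,4'-dibutanoate after two shifts 20 (not isolated)
Conditions: butyric anhydride (10 equiv), N,N-diethylaniline (degassed), Ar, 120 °C, then 190 °C
Reagents that add atoms: butyric anhydride, CCCC(=O)OC(=O)CCC
Why: Three aromatic Claisen rearrangements take place in one flask, each a concerted chair-like [3,3] shift of an aryl allyl ether to an ortho-dienone. The tertiary ether on O4' should react first, near 120 °C, at the hydrogen-bearing C3'; allyl inversion makes the prenyl group, the dienone tautomerises and the phenol is acylated by the anhydride to give 19. At 190 °C the O7 prenyl ether shifts to C6 with inversion, which makes the 1,1-dimethylallyl group, and acylation gives 20. The O5' prenyl ether has both ortho carbons blocked (bromine at C6', acyloxy at C4'), so its ortho-dienone cannot enolise and passes the group on by a Cope shift to the para carbon C2'; the second inversion restores the prenyl group, and tautomerisation and acylation give 21. The closest known reactions are the ortho-Claisen rearrangements of aryl prenyl and aryl 1,1-dimethylallyl ethers and the para-Claisen (Claisen–Cope) rearrangement of 2,6-disubstituted aryl prenyl ethers, run in N,N-diethylaniline with an anhydride that traps the phenols. No ring closes and no stereocentre is formed. Site selectivity (C6 over C8, C2' over C6') rests on the two bromines: a shift to C8 can only revert because its para carbon C4a is substituted, and a shift to C6' can only continue to C2'. Trapping each phenol as its ester removes the O–H needed for the abnormal Claisen drift of the C6 group and for cyclisation of the ortho-prenyl phenol, and it keeps a free 4'-hydroxyl from opening ring C, so C2 should stay S.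

Step 16
Reactants: 21 (2S)-8-bromo-2-[2-bromo-3,4-bis(butanoyloxy)-5,6-bis(3-methylbut-2-enyl)phenyl]-6-(2-methylbut-3-en-2-yl)chroman-7-yl butanoate
Product: 22 (2S)-2-[4,5-bis(butanoyloxy)-2,3-bis(3-methylbut-2-enyl)phenyl]-6-(2-methylbut-3-en-2-yl)chroman-7-yl butanoate
Conditions: Bu3SnH (3 equiv), AIBN (0.2 equiv), toluene, 90 °C
Reagents that add atoms: none
Why: Radical chain hydrodebromination; the tin radical abstracts bromine from both aryl bromides and each aryl radical is quenched by Bu3SnH. Neither aryl radical has an alkene within reach of a five- or six-membered cyclisation, and the phenols are masked as esters.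

Step 17
Reactants: 22 (2S)-2-[4,5-bis(butanoyloxy)-2,3-bis(3-methylbut-2-enyl)phenyl]-6-(2-methylbut-3-en-2-yl)chroman-7-yl butanoate
Product: 23 kazinol E, (2S)-2-[4,5-dihydroxy-2,3-bis(3-methylbut-2-enyl)phenyl]-6-(2-methylbut-3-en-2-yl)chroman-7-ol
Conditions: K2CO3 (cat.), MeOH (degassed), 0 °C → rt; then aq. NH4Cl
Reagents that add atoms: none
Why: Base-catalysed methanolysis of aryl esters at or below room temperature, with oxygen excluded to protect the catechol. With the C8 bromine gone, O1 is a poorer leaving group, so the 4'-phenoxide should not open ring C and C2 should stay S.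

## Compound list

1 | 2-bromoresorcinol | Oc1cccc(O)c1Br | starting material
2 | 3-bromo-2,4-dihydroxybenzaldehyde | O=Cc1ccc(O)c(Br)c1O | intermediate
3 | 1-bromo-3-methylbut-2-ene (prenyl bromide) | CC(C)=CCBr | starting material
4 | 3-bromo-2-hydroxy-4-(3-methylbut-2-enyloxy)benzaldehyde | O=Cc1ccc(OCC=C(C)C)c(Br)c1O | intermediate
5 | 2-bromo-3-hydroxy-4-methoxybenzaldehyde (2-bromoisovanillin) | COc1ccc(C=O)c(Br)c1O | starting material
6 | 2-bromo-3,4-dihydroxybenzaldehyde | O=Cc1ccc(O)c(O)c1Br | intermediate
7 | 2-bromo-3-hydroxy-4-(methoxymethoxy)benzaldehyde | COCOc1ccc(C=O)c(Br)c1O | intermediate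
8 | 2-bromo-4-(methoxymethoxy)-3-(3-methylbut-2-enyloxy)benzaldehyde | COCOc1ccc(C=O)c(Br)c1OCC=C(C)C | intermediate
9 | racemic 1-[2-bromo-4-(methoxymethoxy)-3-(3-methylbut-2-enyloxy)phenyl]ethanol | COCOc1ccc(C(C)O)c(Br)c1OCC=C(C)C | intermediate
10 | 1-[2-bromo-4-(methoxymethoxy)-3-(3-methylbut-2-enyloxy)phenyl]ethanone | COCOc1ccc(C(C)=O)c(Br)c1OCC=C(C)C | intermediate
11 | (E)-1-[2-bromo-4-(methoxymethoxy)-3-(3-methylbut-2-enyloxy)phenyl]-3-[3-bromo-2-hydroxy-4-(3-methylbut-2-enyloxy)phenyl]prop-2-en-1-one | COCOc1ccc(C(=O)/C=C/c2ccc(OCC=C(C)C)c(Br)c2O)c(Br)c1OCC=C(C)C | intermediate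
12 | 1-[2-bromo-4-(methoxymethoxy)-3-(3-methylbut-2-enyloxy)phenyl]-3-[3-bromo-2-hydroxy-4-(3-methylbut-2-enyloxy)phenyl]propan-1-one | COCOc1ccc(C(=O)CCc2ccc(OCC=C(C)C)c(Br)c2O)c(Br)c1OCC=C(C)C | intermediate
13 | (1R)-1-[2-bromo-4-(methoxymethoxy)-3-(3-methylbut-2-enyloxy)phenyl]-3-[3-bromo-2-hydroxy-4-(3-methylbut-2-enyloxy)phenyl]propan-1-ol | O[C@H](CCc1ccc(OCC=C(C)C)c(Br)c1O)c1ccc(OCOC)c(OCC=C(C)C)c1Br | intermediate
14 | (2S)-8-bromo-2-[2-bromo-4-(methoxymethoxy)-3-(3-methylbut-2-enyloxy)phenyl]-7-(3-methylbut-2-enyloxy)chroman | CC(C)=CCOc1ccc2c(c1Br)O[C@H](c1ccc(OCOC)c(OCC=C(C)C)c1Br)CC2 | intermediate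
15 | 3-bromo-4-[(2S)-8-bromo-7-(3-methylbut-2-enyloxy)chroman-2-yl]-2-(3-methylbut-2-enyloxy)phenol | CC(C)=CCOc1ccc2c(c1Br)O[C@H](c1ccc(O)c(OCC=C(C)C)c1Br)CC2 | intermediate
16 | 3-chloro-3-methylbut-1-yne | CC(C)(Cl)C#C | starting material
17 | (2S)-8-bromo-2-[2-bromo-4-(2-methylbut-3-yn-2-yloxy)-3-(3-methylbut-2-enyloxy)phenyl]-7-(3-methylbut-2-enyloxy)chroman | CC(C)=CCOc1ccc2c(c1Br)O[C@H](c1ccc(OC(C)(C)C#C)c(OCC=C(C)C)c1Br)CC2 | intermediate
18 | (2S)-8-bromo-2-[2-bromo-4-(2-methylbut-3-en-2-yloxy)-3-(3-methylbut-2-enyloxy)phenyl]-7-(3-methylbut-2-enyloxy)chroman | CC(C)=CCOc1ccc2c(c1Br)O[C@H](c1ccc(OC(C)(C)C=C)c(OCC=C(C)C)c1Br)CC2 | intermediate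
19 | 3-bromo-4-[(2S)-8-bromo-7-(3-methylbut-2-enyloxy)chroman-2-yl]-6-(3-methylbut-2-enyl)-2-(3-methylbut-2-enyloxy)phenyl butanoate | CC(C)=CCOc1ccc2c(c1Br)O[C@H](c1cc(CC=C(C)C)c(OC(=O)CCC)c(OCC=C(C)C)c1Br)CC2 | intermediate
20 | (2S)-8-bromo-2-[2-bromo-4-(butanoyloxy)-5-(3-methylbut-2-enyl)-3-(3-methylbut-2-enyloxy)phenyl]-6-(2-methylbut-3-en-2-yl)chroman-7-yl butanoate | C=CC(C)(C)c1cc2c(c(Br)c1OC(=O)CCC)O[C@H](c1cc(CC=C(C)C)c(OC(=O)CCC)c(OCC=C(C)C)c1Br)CC2 | intermediate
21 | (2S)-8-bromo-2-[2-bromo-3,4-bis(butanoyloxy)-5,6-bis(3-methylbut-2-enyl)phenyl]-6-(2-methylbut-3-en-2-yl)chroman-7-yl butanoate | C=CC(C)(C)c1cc2c(c(Br)c1OC(=O)CCC)O[C@H](c1c(CC=C(C)C)c(CC=C(C)C)c(OC(=O)CCC)c(OC(=O)CCC)c1Br)CC2 | intermediate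
22 | (2S)-2-[4,5-bis(butanoyloxy)-2,3-bis(3-methylbut-2-enyl)phenyl]-6-(2-methylbut-3-en-2-yl)chroman-7-yl butanoate | C=CC(C)(C)c1cc2c(cc1OC(=O)CCC)O[C@H](c1cc(OC(=O)CCC)c(OC(=O)CCC)c(CC=C(C)C)c1CC=C(C)C)CC2 | intermediate
23 | kazinol E, (2S)-2-[4,5-dihydroxy-2,3-bis(3-methylbut-2-enyl)phenyl]-6-(2-methylbut-3-en-2-yl)chroman-7-ol | C=CC(C)(C)c1cc2c(cc1O)O[C@H](c1cc(O)c(O)c(CC=C(C)C)c1CC=C(C)C)CC2 | target

## Step count and least certain steps

Total: 17 steps. Longest linear sequence: 15 steps (steps 3 to 17, from 5). The ring A branch (steps 1 and 2) joins at step 8.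

**Step 15 (key step).** The crowded para migration on ring B is the most exposed event.
- Bromine may be lost from the bromo-dienone at C6', by transfer to the electron-rich amine solvent or by homolysis, which would let the C5 unit settle at C6'.
- The tertiary ether may fragment to phenol and isoprene before it rearranges.
- Acylation of the hindered O7 and O4' phenols may lag behind the shifts, which would reopen the abnormal Claisen drift and the ring opening that racemises C2.

Fallback: the thermolysis is divided into two operations. From 18, heating at about 120 °C in toluene with butyric anhydride and pyridine should carry only the tertiary ether across and give 19, which is isolated. Then 19 is heated in butyric anhydride with NaO2CCH2CH2CH3 and no aromatic amine, so that no acceptor for bromine is present. This should give 21 by way of 20, where the route is rejoined. This fallback makes no new compound (F0).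

**Step 12.** Silyl activation may not stay on the acetal: ionisation of one or both aryl prenyl ethers to the prenyl cation, followed by C-alkylation of the electron-rich rings, would erode the differentiation of the three oxygens.

Fallback: from 14, all three ethers are cleaved on purpose with HCl in MeOH at 40 °C, where methanol traps the cations. This gives the triol (2S)-8-bromo-2-(2-bromo-3,4-dihydroxyphenyl)chroman-7-ol F1. The two hydroxyls that flank a bromine (O7 and O5') are the more acidic, so two equivalents of 3 with KHCO3 in DMF should alkylate them and leave O4' free, which returns the route to 15.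

**Step 16.** The radical chain may be diverted: tin radicals may add to the terminal vinyl group, or abstraction at the buried C6' bromine may be slow and leave one bromine in place.

Fallback: an ionic debromination. From 21, methanolysis with K2CO3 in MeOH gives (2S)-8-bromo-2-[2-bromo-3,4-dihydroxy-5,6-bis(3-methylbut-2-enyl)phenyl]-6-(2-methylbut-3-en-2-yl)chroman-7-ol F2. MOMCl with i-Pr2NEt gives (2S)-8-bromo-2-[2-bromo-3,4-bis(methoxymethoxy)-5,6-bis(3-methylbut-2-enyl)phenyl]-7-(methoxymethoxy)-6-(2-methylbut-3-en-2-yl)chroman F3. Bromine–lithium exchange with t-BuLi in THF at −78 °C and quenching with MeOH gives (2S)-2-[4,5-bis(methoxymethoxy)-2,3-bis(3-methylbut-2-enyl)phenyl]-7-(methoxymethoxy)-6-(2-methylbut-3-en-2-yl)chroman F4. MOM ethers are preferred to silyl ethers here, because an aryllithium next to a silyl ether can take the silyl group from oxygen. TMSOTf with 2,2'-bipyridyl, then water, removes the MOM groups and the route ends at 23.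

**Step 4.** Alkylation may go to the wrong hydroxyl or to both: the bromine next to the 3-hydroxyl raises its acidity and narrows the gap to the 4-hydroxyl.

Fallback: the order of the two alkylations is reversed through the dianion. From 6, NaH (2.2 equiv) in DMSO followed by one equivalent of 3 should alkylate the more basic 3-oxide and give 2-bromo-4-hydroxy-3-(3-methylbut-2-enyloxy)benzaldehyde F5. MOMCl with i-Pr2NEt then protects the 4-hydroxyl and returns the route to 8.

**Step 13.** Alkylation at the tertiary propargylic centre may be slow. The phenoxide then has time to open ring C through the para-quinone methide, with erosion of C2, and 16 may be consumed by elimination to the enyne.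

Fallback: the tertiary allyl ether is made directly. From 15, tert-butyl 2-methylbut-3-en-2-yl carbonate F6 (from 2-methylbut-3-en-2-ol and di-tert-butyl dicarbonate) and the zerovalent palladium complex Pd(PPh3)4 in THF at 0 °C should give the π-allyl complex, which the phenoxide attacks at the more substituted terminus. The route is rejoined at 18, and compound 17 and step 14 are bypassed.

## Further compounds

F0 | step 15 | none | none
F1 | step 12 | (2S)-8-bromo-2-(2-bromo-3,4-dihydroxyphenyl)chroman-7-ol | Oc1ccc2c(c1Br)O[C@H](c1ccc(O)c(O)c1Br)CC2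
F2 | step 16 | (2S)-8-bromo-2-[2-bromo-3,4-dihydroxy-5,6-bis(3-methylbut-2-enyl)phenyl]-6-(2-methylbut-3-en-2-yl)chroman-7-ol | C=CC(C)(C)c1cc2c(c(Br)c1O)O[C@H](c1c(Br)c(O)c(O)c(CC=C(C)C)c1CC=C(C)C)CC2
F3 | step 16 | (2S)-8-bromo-2-[2-bromo-3,4-bis(methoxymethoxy)-5,6-bis(3-methylbut-2-enyl)phenyl]-7-(methoxymethoxy)-6-(2-methylbut-3-en-2-yl)chroman | C=CC(C)(C)c1cc2c(c(Br)c1OCOC)O[C@H](c1c(Br)c(OCOC)c(OCOC)c(CC=C(C)C)c1CC=C(C)C)CC2
F4 | step 16 | (2S)-2-[4,5-bis(methoxymethoxy)-2,3-bis(3-methylbut-2-enyl)phenyl]-7-(methoxymethoxy)-6-(2-methylbut-3-en-2-yl)chroman | C=CC(C)(C)c1cc2c(cc1OCOC)O[C@H](c1cc(OCOC)c(OCOC)c(CC=C(C)C)c1CC=C(C)C)CC2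
F5 | step 4 | 2-bromo-4-hydroxy-3-(3-methylbut-2-enyloxy)benzaldehyde | O=Cc1ccc(O)c(OCC=C(C)C)c1Br
F6 | step 13 | tert-butyl 2-methylbut-3-en-2-yl carbonate | C=CC(C)(C)OC(=O)OC(C)(C)C
A1 | alternative 1 | methyl (2S,3R)-cis-2-[4,5-bis(methoxymethoxy)-2,3-bis(3-methylbut-2-enyl)phenyl]-6-(3-methylbut-2-enyloxy)-2,3-dihydrobenzofuran-3-carboxylate | CC(C)=CCOc1ccc2c(c1)O[C@H](c1cc(OCOC)c(OCOC)c(CC=C(C)C)c1CC=C(C)C)[C@@H]2C(=O)OC
A2 | alternative 1 | methyl 2-diazo-2-[2-{[4,5-bis(methoxymethoxy)-2,3-bis(3-methylbut-2-enyl)phenyl]methoxy}-4-(3-methylbut-2-enyloxy)phenyl]acetate | COC(=O)C(=[N+]=[N-])c1ccc(OCC=C(C)C)cc1OCc1cc(OCOC)c(OCOC)c(CC=C(C)C)c1CC=C(C)C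
A3 | alternative 2 | (2S)-2-[4,5-bis(methoxymethoxy)-2,3-bis(3-methylbut-2-enyl)phenyl]-7-(3-methylbut-2-enyloxy)chroman | CC(C)=CCOc1ccc2c(c1)O[C@H](c1cc(OCOC)c(OCOC)c(CC=C(C)C)c1CC=C(C)C)CC2
A4 | alternative 2 | 1-iodo-3-(3-methylbut-2-enyloxy)benzene | CC(C)=CCOc1cccc(I)c1
A5 | alternative 2 | (1S)-3-bromo-1-[4,5-bis(methoxymethoxy)-2,3-bis(3-methylbut-2-enyl)phenyl]propan-1-ol | O[C@H](c1cc(OCOC)c(OCOC)c(CC=C(C)C)c1CC=C(C)C)CCBr
A6 | alternative 3 | (2S)-2-[4,5-bis(methoxymethoxy)-2,3-bis(3-methylbut-2-enyl)phenyl]-7-(tert-butyldimethylsilyloxy)chroman | CC(C)(C)[Si](C)(C)Oc1ccc2c(c1)O[C@H](c1cc(OCOC)c(OCOC)c(CC=C(C)C)c1CC=C(C)C)CC2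
A7 | alternative 3 | (2S)-2-[3,4-bis(methoxymethoxy)-5,8-dihydronaphthalen-1-yl]-7-(tert-butyldimethylsilyloxy)chroman | CC(C)(C)[Si](C)(C)Oc1ccc2c(c1)O[C@H](c1cc(OCOC)c(OCOC)c3c1CC=CC3)CC2
A8 | alternative 3 | 2,2'-{3-[(2S)-7-(tert-butyldimethylsilyloxy)chroman-2-yl]-5,6-bis(methoxymethoxy)-1,2-phenylene}diacetaldehyde | CC(C)(C)[Si](C)(C)Oc1ccc2c(c1)O[C@H](c1cc(OCOC)c(OCOC)c(CC=O)c1CC=O)CC2
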